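Cedar and alder took the 0.20 M of starting material and 3.0 mM of initiator of the dusk and summer runs, so I had reagent and time to turn.

| flask | starting material | reagent | initiator | remark | time |
|---|---|---|---|---|---|
| dusk | 0.20 M | 0.20 M | 3 mM | run made earlier |  |
| summer | 0.20 M | 0.41 M | 3 mM | run made earlier |  |
| cedar | 0.20 M | 0.180 M | 3.0 mM |  | 15 min |
| alder | 0.20 M | 0.360 M | 3.0 mM |  | 15 min |

| run | time / min | starting material / % | product / % |
|---|---|---|---|
| dusk | 0.500 | 94 | 5 |
| dusk | 1.33 | 83 | 14 |
| dusk | 2.50 | 74 | 19 |
| dusk | 4.00 | 66 | 27 |
| dusk | 6.00 | 53 | 39 |
| dusk | 8.00 | 49 | 45 |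
| summer | 1.33 | 85 | 10 |
| summer | 2.50 | 76 | 18 |
| summer | 4.00 | 66 | 26 |
| summer | 5.00 | 56 | 32 |
| summer | 6.00 | 57 | 39 |
| summer | 8.00 | 50 | 44 |

(each reading ± 1.5 percentage points)

- what has gone from starting material into another species counts as reacted, even if it can come back

* part of the starting material that has reacted at the end, cedar
* part of the starting material that has reacted at the end, alder
* what raising the concentration of reagent from its lowest to its highest value here does to the part of the starting material that has reacted (changes below 5 percentage points count as none) (it rises / no change / it falls)

I worked in decades: the common logarithm of charged over left.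

1. Reagent. By hand, a first-order dependence would have made summer, with twice the reagent of dusk, lose decades twice as fast. Dusk lost 0.0387 min⁻¹ and summer 0.0376 min⁻¹. The last readings differed by less than the scatter of 1.5 percentage points, and the order in reagent read −0.0400, so I took zero order and expected the same outcome in cedar and alder.

2. Time. By hand, a steady decade rate would give a straight line. Pooling both runs, the rate was 0.0451 min⁻¹ up to 4.00 min, then 0.0312 min⁻¹ beyond it, which was slower.

3. My reckoning. I applied that fall once more, giving 0.0216 min⁻¹ over the last 7.00 min. The decades lost by the end of either flask then came to 0.457. That left 34.9 %, so 65.1 % had reacted. At one reagent per starting material, cedar's reagent, the limiting reagent, would end near 0.0499 M, below the tested range.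

4. The forecast. It gave 61 % for cedar (54 % to 69 %) and 63 % for alder (57 % to 71 %), with no change, calling the rate “effectively zero order in reagent”. Both figures stood below mine.

Cedar gave 64.8 % and alder 64.8 %, a difference of 0 points, so the trend was no change, with 31.8 % and 65.9 % of the charged reagent still free.

initiator → 2 initiating radical (k = 0.00142 s⁻¹); starting material + initiating radical → capped initiator + first chain carrier (k = 19700 L mol⁻¹ s⁻¹); reagent + first chain carrier ⇌ product + second chain carrier (K = 0.966, k = 16400 L mol⁻¹ s⁻¹); starting material + second chain carrier → released group + first chain carrier (k = 1280 L mol⁻¹ s⁻¹); 2 second chain carrier → ended chains (k = 3.00 × 10⁶ L mol⁻¹ s⁻¹); starting material + released group ⇌ idle adduct, settled at all times (K = 5.30 L mol⁻¹); crystals ⇌ released group, rate k7*(cs7 - [released group]) while solid is left; crystals form when [released group] > cs7 (solubility = 9.60 mM, k = 0.00932 s⁻¹) Cedar's decades came to 0.453 against my 0.457. A neighbour flask, cedar with 0.0051 M of initiator, kept 26 % of its starting material, which is 0.583 decades. Set against cedar's 0.453 and an initiator ratio of 1.70, that gives a logarithmic slope in initiator of 0.475.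

(The data were generated by integration for substances that don't exist.)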